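**Retrosynthetic overview**
1. Target 29 ⇐ diol allyl ester 27 (acetylation, deallylation) ⇐ C8 ketone 26 (methyl addition) ⇐ epoxy ketone 25 (SmI2) ⇐ methyl ketone 24 (Horner–Wadsworth–Emmons at C13).
2. Key disconnection C9–C11: intermolecular Michael addition of the C9 lithium enolate of bicyclic epoxy ketone 21 to enone fragment 22.
3. 21 ⇐ cis-decalone 18 (Saegusa–Ito, nucleophilic epoxidation puts oxygen on C6) ⇐ dione 14 (ring A carbonyl removed by Wolff–Kishner).
4. Ring A is made first (acid cyclisation of geranic acid; resolution fixes C5). Ring B is closed second at C9–C10 by intramolecular Michael addition of β-keto ester 12 onto the ring A enone, which fixes the cis ring fusion and the angular methyl.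
5. C6, C9 and C8 are then set by attack on the convex face of the cis-decalin.

Numbering: bicyclic compounds are numbered like labdanes (C4 gem-dimethyl, C5 ring-fusion CH, C6–C9 ring B, C10 carries the angular methyl); "cis-decalin" means H-5 and the C10 methyl are cis.
Assumption: with (S)-1-phenylethylamine the less soluble salt is that of the (S)-acid (checked by rotation); if it is the other one, the (R)-amine is used.

**Step 1**
Reactants: 1 geranic acid [(2E)-3,7-dimethylocta-2,6-dienoic acid]
Product: 2 (±)-α-cyclogeranic acid (rac-2,6,6-trimethylcyclohex-2-ene-1-carboxylic acid)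
Conditions: 85% H3PO4, 95 °C; crystallise
Reagents that add atoms: none
Why: Acid-mediated cationic olefin cyclisation (tertiary cation captured by the 2,3-alkene, proton loss to the α isomer) builds ring A with the gem-dimethyl group and the future C10 methyl; the product is racemic.

**Step 2**
Reactants: 2 (±)-α-cyclogeranic acid
Product: 3 (S)-1-phenylethylammonium (1S)-2,6,6-trimethylcyclohex-2-ene-1-carboxylate (crystalline salt)
Conditions: (S)-1-phenylethylamine, acetone, recrystallise to constant rotation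
Reagents that add atoms: (S)-1-phenylethylamine, C[C@H](N)c1ccccc1
Why: Classical resolution by diastereomeric salt crystallisation fixes the only stereocentre of the monocyclic series (future C5) as S.

**Step 3**
Reactants: 3 (S)-amine salt of (S)-α-cyclogeranic acid
Product: 5 (S)-α-cyclogeraniol [(1S)-2,6,6-trimethylcyclohex-2-en-1-yl]methanol, via free (S)-α-cyclogeranic acid 4 (not isolated)
Conditions: 2 M HCl, Et2O, dry extract; then LiAlH4, Et2O, 0 °C → rt
Reagents that add atoms: none
Why: Acid–base liberation of the acid followed by LiAlH4 reduction to the primary alcohol, which does not touch the stereocentre.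

**Step 4**
Reactants: 5 (S)-α-cyclogeraniol
Product: 6 (S)-α-cyclocitral [(1S)-2,6,6-trimethylcyclohex-2-ene-1-carbaldehyde]
Conditions: Dess–Martin periodinane, NaHCO3, CH2Cl2, 0 °C; used at once
Reagents that add atoms: none
Why: Buffered Dess–Martin oxidation gives the α-branched β,γ-unsaturated aldehyde without epimerisation or alkene migration.

**Step 5**
Reactants: 6 (S)-α-cyclocitral
Product: 7 methyl (2E)-3-[(1S)-2,6,6-trimethylcyclohex-2-en-1-yl]prop-2-enoate
Conditions: Ph3P=CHCO2Me, toluene, 80 °C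
Reagents that add atoms: methyl (triphenylphosphoranylidene)acetate, COC(=O)C=P(c1ccccc1)(c1ccccc1)c1ccccc1
Why: Wittig olefination with a stabilised, non-basic ylide adds C7 and C8 without epimerising the aldehyde.

**Step 6**
Reactants: 7 E-enoate
Product: 8 methyl 3-[(1S)-2,6,6-trimethylcyclohex-2-en-1-yl]propanoate
Conditions: H2 (1 atm), RhCl(PPh3)3 (5 mol %), benzene–EtOH, rt
Reagents that add atoms: none
Why: Homogeneous hydrogenation reduces only the unhindered disubstituted conjugated alkene; the hindered trisubstituted ring alkene neither reacts nor migrates.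

**Step 7**
Reactants: 8 saturated ester
Product: 9 methyl 3-[(1S)-2,6,6-trimethyl-4-oxocyclohex-2-en-1-yl]propanoate
Conditions: CrO3, 3,5-dimethylpyrazole, CH2Cl2, −20 °C
Reagents that add atoms: chromium trioxide, O=[Cr](=O)=O
Why: Allylic oxidation of the ring CH2 next to the vinylic CH gives the ring A enone (C2 carbonyl) under non-basic conditions that leave C5 untouched.

**Step 8**
Reactants: 9 enone ester
Product: 10 3-[(1S)-2,6,6-trimethyl-4-oxocyclohex-2-en-1-yl]propanoic acid
Conditions: LiOH, THF–H2O, 0 °C → rt; then 1 M HCl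
Reagents that add atoms: lithium hydroxide, [Li+].[OH-]
Why: Saponification of the unhindered methyl ester at low temperature; the hindered γ-hydrogen at C5 is not removed by hydroxide.

**Step 9**
Reactants: 10 enone acid
Product: 12 methyl 3-oxo-5-[(1S)-2,6,6-trimethyl-4-oxocyclohex-2-en-1-yl]pentanoate, via acyl imidazolide 11 (not isolated)
Conditions: 1,1'-carbonyldiimidazole, THF, rt; then KO2CCH2CO2Me, MgCl2, Et3N, MeCN, rt; 1 M HCl work-up
Reagents that add atoms: methyl potassium malonate, COC(=O)CC(=O)[O-].[K+]; 1,1'-carbonyldiimidazole, O=C(n1ccnc1)n1ccnc1 (its imidazolyl group is carried only by intermediate 11)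
Why: Masamune decarboxylative Claisen condensation gives the β-keto ester (C9 nucleophile) under nearly neutral conditions compatible with the enone.

**Step 10**
Reactants: 12 β-keto ester
Product: 13 methyl (5S,10R)-4,4,10-trimethyl-2,8-dioxo-cis-decalin-9-carboxylate (C9 epimers and enol)
Conditions: Cs2CO3 (0.3 equiv), MeCN, rt
Reagents that add atoms: none
Why: Intramolecular Michael addition (6-exo) of the soft β-keto ester carbon to the β,β-disubstituted ring A enone; the tether on C5 can reach C10 only from its own face, so ring B is cis-fused and the C10 methyl ends cis to H-5.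

**Step 11**
Reactants: 13 bicyclic diketo ester
Product: 14 (5S,10R)-4,4,10-trimethyl-cis-decalin-2,8-dione
Conditions: LiCl, DMSO, H2O, 150 °C
Reagents that add atoms: none
Why: Krapcho dealkoxycarbonylation removes the ester; no stereocentre is α to either ketone.

**Step 12**
Reactants: 14 dione
Product: 15 (5S,10S)-8,8-ethylenedioxy-4,4,10-trimethyl-cis-decalin-2-one
Conditions: ethylene glycol (1.2 equiv), p-TsOH (cat.), benzene, reflux, Dean–Stark
Reagents that add atoms: ethylene glycol, OCCO
Why: Thermodynamically controlled ketalisation selects C8, because a ketal at C2 would put an oxygen 1,3-diaxial to both the C10 methyl and the axial C4 methyl.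

**Step 13**
Reactants: 15 keto ketal
Product: 17 (5S,10S)-8,8-ethylenedioxy-4,4,10-trimethyl-cis-decalin, via hydrazone 16 (not isolated)
Conditions: N2H4·H2O, KOH, diethylene glycol, 130 → 200 °C
Reagents that add atoms: hydrazine hydrate, NN.O (its nitrogen is carried only by intermediate 16)
Why: Wolff–Kishner (Huang-Minlon) reduction removes the hindered C2 carbonyl while the base-stable ketal survives.

**Step 14**
Reactants: 17 ketal
Product: 18 (5S,10S)-4,4,10-trimethyl-cis-decalin-8-one
Conditions: 1 M HCl, THF, rt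
Reagents that add atoms: water, O
Why: Acid-catalysed ketal hydrolysis frees the C8 ketone.

**Step 15**
Reactants: 18 cis-decalone
Product: 20 (5S,10S)-4,4,10-trimethyl-cis-decal-6-en-8-one, via silyl enol ether 19 (not isolated)
Conditions: LiN(iPr)2, THF, −78 °C, Me3SiCl; then Pd(OAc)2, MeCN, rt
Reagents that add atoms: chlorotrimethylsilane, C[Si](C)(C)Cl (silyl group carried only by intermediate 19)
Why: Saegusa–Ito oxidation; kinetic deprotonation occurs at C7 and not at the neopentyl C9, and only the C6=C7 enone can form because C10 is quaternary.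

**Step 16**
Reactants: 20 enone
Product: 21 (5S,6R,7R,10S)-6,7-epoxy-4,4,10-trimethyl-cis-decalin-8-one (epoxide cis to the angular methyl)
Conditions: 30% H2O2, NaOH (cat.), MeOH, 0 °C, short reaction time
Reagents that add atoms: hydrogen peroxide, OO
Why: Weitz–Scheffer nucleophilic epoxidation; hydroperoxide attacks C6 on the convex face of the folded cis-decalin, away from the axial C1 methylene, which places the C6 oxygen cis to the angular methyl.

**Step 17**
Reactants: 21 epoxy ketone; 22 3-(trimethylsilyl)but-3-en-2-one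
Product: 24 (5S,6R,7R,9S,10R)-6,7-epoxy-4,4,10-trimethyl-9-(3-oxobutyl)-cis-decalin-8-one, via silyl ketone adduct 23 (not isolated)
Conditions: LiN(iPr)2, THF, −78 °C; 22, −78 → −30 °C; aq NH4Cl; then KF, MeOH, 0 °C
Reagents that add atoms: none
Why: Intermolecular Michael addition (Stork–Ganem α-silyl enone) of the C9 lithium enolate, which forms regiospecifically because C7 is an epoxide CH; axial attack on the convex face, anti to the axial C1 on C10, puts the side chain cis to the angular methyl, and fluoride then removes the silyl group.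

**Step 18**
Reactants: 24 epoxy diketone
Product: 25 allyl (2E)-5-[(5S,6R,7R,9S,10R)-6,7-epoxy-4,4,10-trimethyl-8-oxo-cis-decalin-9-yl]-3-methylpent-2-enoate
Conditions: (EtO)2P(O)CH2CO2CH2CH=CH2, NaH, THF, 0 → 45 °C; chromatography removes the minor Z isomer
Reagents that add atoms: allyl diethylphosphonoacetate, CCOP(=O)(CC(=O)OCC=C)OCC
Why: Horner–Wadsworth–Emmons olefination reacts only at the unhindered methyl ketone and favours the E trisubstituted enoate (expect roughly 5:1).

**Step 19**
Reactants: 25 epoxy keto ester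
Product: 26 allyl (2E)-5-[(5S,6S,9S,10R)-6-hydroxy-4,4,10-trimethyl-8-oxo-cis-decalin-9-yl]-3-methylpent-2-enoate
Conditions: SmI2 (2.5 equiv), THF–MeOH, −78 °C
Reagents that add atoms: none
Why: Single-electron reductive cleavage of the C7–O bond of the α,β-epoxy ketone gives the β-hydroxy ketone regiospecifically, with the C6 configuration of the epoxide retained.

**Step 20**
Reactants: 26 β-hydroxy ketone
Product: 27 allyl (2E)-5-[(5S,6S,8S,9S,10R)-6,8-dihydroxy-4,4,8,10-tetramethyl-cis-decalin-9-yl]-3-methylpent-2-enoate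
Conditions: MeMgBr (4 equiv), CeCl3 (4 equiv), THF, −78 °C; aq NH4Cl
Reagents that add atoms: methylmagnesium bromide, C[Mg]Br
Why: Organocerium (Imamoto) 1,2-addition to the enolisable ketone in the presence of the ester; equatorial attack from the convex face (axial approach is blocked by the 1,3-diaxial C1 methylene) gives the axial 8-OH trans to the angular methyl.

**Step 21**
Reactants: 27 diol
Product: 28 allyl (2E)-5-[(5S,6S,8S,9S,10R)-6-acetoxy-8-hydroxy-4,4,8,10-tetramethyl-cis-decalin-9-yl]-3-methylpent-2-enoate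
Conditions: Ac2O, pyridine, DMAP (cat.), CH2Cl2, 0 °C → rt
Reagents that add atoms: acetic anhydride, CC(=O)OC(C)=O
Why: Selective acylation of the secondary 6-OH; the hindered tertiary axial 8-OH does not react.

**Step 22**
Reactants: 28 acetate allyl ester
Product: 29 (2E)-5-[(5S,6S,8S,9S,10R)-6-acetoxy-8-hydroxy-4,4,8,10-tetramethyl-cis-decalin-9-yl]-3-methylpent-2-enoic acid (target)
Conditions: Pd(PPh3)4 (5 mol %), morpholine, THF, rt
Reagents that add atoms: none
Why: Tsuji–Trost-type allyl transfer to morpholine frees the acid under neutral conditions that leave the acetate, the tertiary alcohol and the E-alkene untouched.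

**Compound list**
1 | geranic acid, (2E)-3,7-dimethylocta-2,6-dienoic acid | CC(C)=CCC/C(C)=C/C(=O)O | starting material
2 | (±)-α-cyclogeranic acid | OC(=O)C1C(C)=CCCC1(C)C | intermediate
3 | (S)-1-phenylethylammonium (1S)-2,6,6-trimethylcyclohex-2-ene-1-carboxylate | [O-]C(=O)[C@@H]1C(C)=CCCC1(C)C.C[C@H]([NH3+])c1ccccc1 | intermediate
4 | (S)-α-cyclogeranic acid (not isolated) | OC(=O)[C@@H]1C(C)=CCCC1(C)C | intermediate
5 | (S)-α-cyclogeraniol | OC[C@@H]1C(C)=CCCC1(C)C | intermediate
6 | (S)-α-cyclocitral | O=C[C@@H]1C(C)=CCCC1(C)C | intermediate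
7 | methyl (2E)-3-[(1S)-2,6,6-trimethylcyclohex-2-en-1-yl]prop-2-enoate | COC(=O)/C=C/[C@@H]1C(C)=CCCC1(C)C | intermediate
8 | methyl 3-[(1S)-2,6,6-trimethylcyclohex-2-en-1-yl]propanoate | COC(=O)CC[C@@H]1C(C)=CCCC1(C)C | intermediate
9 | methyl 3-[(1S)-2,6,6-trimethyl-4-oxocyclohex-2-en-1-yl]propanoate | COC(=O)CC[C@@H]1C(C)=CC(=O)CC1(C)C | intermediate
10 | 3-[(1S)-2,6,6-trimethyl-4-oxocyclohex-2-en-1-yl]propanoic acid | OC(=O)CC[C@@H]1C(C)=CC(=O)CC1(C)C | intermediate
11 | acyl imidazolide of 10 (not isolated) | O=C(CC[C@@H]1C(C)=CC(=O)CC1(C)C)n1ccnc1 | intermediate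
12 | methyl 3-oxo-5-[(1S)-2,6,6-trimethyl-4-oxocyclohex-2-en-1-yl]pentanoate | COC(=O)CC(=O)CC[C@@H]1C(C)=CC(=O)CC1(C)C | intermediate
13 | methyl (5S,10R)-4,4,10-trimethyl-2,8-dioxo-cis-decalin-9-carboxylate (C9 unassigned) | C1CC(=O)C(C(=O)OC)[C@]2(C)CC(=O)CC(C)(C)[C@H]12 | intermediate
14 | (5S,10R)-4,4,10-trimethyl-cis-decalin-2,8-dione | C1CC(=O)C[C@]2(C)CC(=O)CC(C)(C)[C@H]12 | intermediate
15 | (5S,10S)-8,8-ethylenedioxy-4,4,10-trimethyl-cis-decalin-2-one | C1CC2(OCCO2)C[C@]3(C)CC(=O)CC(C)(C)[C@H]13 | intermediate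
16 | C2 hydrazone of 15 (not isolated) | C1CC2(OCCO2)C[C@]3(C)CC(=NN)CC(C)(C)[C@H]13 | intermediate
17 | (5S,10S)-8,8-ethylenedioxy-4,4,10-trimethyl-cis-decalin | C1CC2(OCCO2)C[C@]3(C)CCCC(C)(C)[C@H]13 | intermediate
18 | (5S,10S)-4,4,10-trimethyl-cis-decalin-8-one | C1CC(=O)C[C@]2(C)CCCC(C)(C)[C@H]12 | intermediate
19 | (5S,10S)-4,4,10-trimethyl-8-(trimethylsilyloxy)-cis-decal-7-ene (not isolated) | C1C=C(O[Si](C)(C)C)C[C@]2(C)CCCC(C)(C)[C@H]12 | intermediate
20 | (5S,10S)-4,4,10-trimethyl-cis-decal-6-en-8-one | C1=CC(=O)C[C@]2(C)CCCC(C)(C)[C@H]12 | intermediate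
21 | (5S,6R,7R,10S)-6,7-epoxy-4,4,10-trimethyl-cis-decalin-8-one | O1[C@H]2[C@@H]1C(=O)C[C@]3(C)CCCC(C)(C)[C@H]23 | intermediate
22 | 3-(trimethylsilyl)but-3-en-2-one | CC(=O)C(=C)[Si](C)(C)C | starting material
23 | (5S,6R,7R,9S,10R)-6,7-epoxy-4,4,10-trimethyl-9-[3-oxo-2-(trimethylsilyl)butyl]-cis-decalin-8-one (silyl carbon unassigned; not isolated) | O1[C@H]2[C@@H]1C(=O)[C@@H](CC([Si](C)(C)C)C(C)=O)[C@]3(C)CCCC(C)(C)[C@H]23 | intermediate
24 | (5S,6R,7R,9S,10R)-6,7-epoxy-4,4,10-trimethyl-9-(3-oxobutyl)-cis-decalin-8-one | O1[C@H]2[C@@H]1C(=O)[C@@H](CCC(C)=O)[C@]3(C)CCCC(C)(C)[C@H]23 | intermediate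
25 | allyl (2E)-5-[(5S,6R,7R,9S,10R)-6,7-epoxy-4,4,10-trimethyl-8-oxo-cis-decalin-9-yl]-3-methylpent-2-enoate | O1[C@H]2[C@@H]1C(=O)[C@@H](CC/C(C)=C/C(=O)OCC=C)[C@]3(C)CCCC(C)(C)[C@H]23 | intermediate
26 | allyl (2E)-5-[(5S,6S,9S,10R)-6-hydroxy-4,4,10-trimethyl-8-oxo-cis-decalin-9-yl]-3-methylpent-2-enoate | O[C@H]1CC(=O)[C@@H](CC/C(C)=C/C(=O)OCC=C)[C@]2(C)CCCC(C)(C)[C@H]12 | intermediate
27 | allyl (2E)-5-[(5S,6S,8S,9S,10R)-6,8-dihydroxy-4,4,8,10-tetramethyl-cis-decalin-9-yl]-3-methylpent-2-enoate | O[C@H]1C[C@](C)(O)[C@@H](CC/C(C)=C/C(=O)OCC=C)[C@]2(C)CCCC(C)(C)[C@H]12 | intermediate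
28 | allyl (2E)-5-[(5S,6S,8S,9S,10R)-6-acetoxy-8-hydroxy-4,4,8,10-tetramethyl-cis-decalin-9-yl]-3-methylpent-2-enoate | CC(=O)O[C@H]1C[C@](C)(O)[C@@H](CC/C(C)=C/C(=O)OCC=C)[C@]2(C)CCCC(C)(C)[C@H]12 | intermediate
29 | (5S,6S,8S,9S,10R,13E)-6-acetoxy-8-hydroxylabd-13-en-15-oic acid with cis ring fusion | CC(=O)O[C@H]1C[C@](C)(O)[C@@H](CC/C(C)=C/C(=O)O)[C@]2(C)CCCC(C)(C)[C@H]12 | target

**Total step count:** 22.
**Longest linear sequence:** 22 steps (1 → 29; fragment 22 is bought).

**Three steps most likely to fail**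

Step 16 (face of the epoxidation). The stereoelectronically preferred axial attack at C6 is on the hindered face, so the epoxide trans to the angular methyl may compete. The fallback sets out from enone 20 and comes back at epoxy ketone 21. Luche reduction (NaBH4, CeCl3, MeOH, −40 °C; hydride from the convex face) gives the allylic alcohol with 8-OH trans to the angular methyl F1. Silylation (tBuMe2SiOTf, 2,6-lutidine) gives its silyl ether F2. mCPBA with NaHCO3 then epoxidises anti to the bulky pseudoaxial silyloxy group, that is cis to the angular methyl, giving epoxy silyl ether F3. Bu4NF gives epoxy alcohol F4, and Dess–Martin oxidation gives 21.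

Step 17 (Michael addition at the neopentyl C9 enolate). The hindered enolate may polymerise or deprotonate the acceptor instead of adding. The fallback sets out from epoxy ketone 21 and comes back at diketone 24. The same lithium enolate is alkylated in an SN2 reaction with 2-(2-iodoethyl)-2-methyl-1,3-dioxolane (THF–DMPU, −78 → −20 °C), a masked 3-oxobutyl electrophile that cannot polymerise, to give side-chain ketal F5. Pyridinium p-toluenesulfonate in wet acetone then gives 24.

Step 20 (face of the methyl addition). The axial side chain on C9 hinders equatorial attack, so the C8 epimer may form.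

**Further compounds**
F1 | step 16 | (5S,10S)-4,4,10-trimethyl-cis-decal-6-en-8-ol, 8-OH trans to the angular methyl | C1=C[C@H](O)C[C@]2(C)CCCC(C)(C)[C@H]12
F2 | step 16 | tert-butyldimethylsilyl ether of F1 | C1=C[C@H](O[Si](C)(C)C(C)(C)C)C[C@]2(C)CCCC(C)(C)[C@H]12
F3 | step 16 | 6,7-epoxide of F2, epoxide cis to the angular methyl | O1[C@H]2[C@@H]1[C@H](O[Si](C)(C)C(C)(C)C)C[C@]3(C)CCCC(C)(C)[C@H]23
F4 | step 16 | 6,7-epoxy-4,4,10-trimethyl-cis-decalin-8-ol (desilylated F3) | O1[C@H]2[C@@H]1[C@H](O)C[C@]3(C)CCCC(C)(C)[C@H]23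
F5 | step 17 | ethylene ketal of 24 at the side-chain ketone | O1[C@H]2[C@@H]1C(=O)[C@@H](CCC1(C)OCCO1)[C@]3(C)CCCC(C)(C)[C@H]23
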